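**Retrosynthetic overview**
1. Target 17 ⇐ tri-O-benzyl ether 16 by hydrogenolysis of the three aryl benzyl ethers.
2. 16 ⇐ bis(malonyl dichloride) 11 + 2 × enol silane 13. In each pyrone ring (O1, C2–C6) the O1/C6-ethyl/C5-methyl fragment is the enol of symmetrical 3-pentanone, and C2–C3–C4 is a malonyl unit whose central carbon C3 already carries the bridging CH2. C4–C5 and O1–C2 are cut in both rings.
3. 11 ⇐ tetra-acid 10 ⇐ bis(Meldrum's acid) 9 ⇐ dialdehyde 6 + Meldrum's acid 7 (reductive Knoevenagel makes both CH2–C3 bonds).
4. 6 ⇐ phloroglucinol 3 by C-acylation with (R)-2-methylbutanoyl chloride 2, double formylation and O-benzylation; the only stereocentre is bought in with acid 1.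
5. Ring order: the benzene ring is present from the start; both pyrone rings are closed last, together, in the key step.

Key step: step 9

Assumption: (R)-2-methylbutanoic acid 1 is bought in high enantiomeric purity. The stereocentre of the target is R by CIP analysis of its SMILES and is carried through unchanged. The E/Z composition of 13 has no bearing on the product.

**Step 1**
Reactants: 1 (R)-2-methylbutanoic acid
Product: 2 (R)-2-methylbutanoyl chloride
Conditions: (COCl)2 (1.2 equiv), DMF (cat.), CH2Cl2, 0 °C → rt; volatiles removed, used crude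
Reagents that add atoms: oxalyl chloride, O=C(Cl)C(Cl)=O
Why: Vilsmeier-catalysed acid chloride formation without any base gives no ketene, so the α-centre should be retained.

**Step 2**
Reactants: 3 phloroglucinol; 2 (R)-2-methylbutanoyl chloride
Product: 4 (R)-2-methyl-1-(2,4,6-trihydroxyphenyl)butan-1-one
Conditions: AlCl3 (3.5 equiv), PhNO2/CH2Cl2, 0 °C → rt; ice/1 M HCl
Reagents that add atoms: none
Why: Friedel–Crafts C-acylation of the very nucleophilic triphenol should stop at the mono-ketone because the first acyl group deactivates the ring, and capture of the acylium at low temperature should outrun its deprotonation to a ketene, so the stereocentre is expected to survive (enantiomeric purity to be checked by chiral HPLC at this stage).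

**Step 3**
Reactants: 4 (R)-2-methyl-1-(2,4,6-trihydroxyphenyl)butan-1-one
Product: 5 (R)-2,4,6-trihydroxy-5-(2-methylbutanoyl)benzene-1,3-dicarbaldehyde
Conditions: Cl2CHOMe (5 equiv), TiCl4 (7 equiv), CH2Cl2, −10 °C → rt; then ice/1 M HCl
Reagents that add atoms: dichloromethyl methyl ether, COC(Cl)Cl; water, O
Why: Rieche formylation of the titanium phenoxide should substitute both remaining ring positions, each ortho/para to three oxygens, while the Ti-chelated ketone with its single α-hydrogen has no enolisation or chromone pathway open to it.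

**Step 4**
Reactants: 5 (R)-2,4,6-trihydroxy-5-(2-methylbutanoyl)benzene-1,3-dicarbaldehyde
Product: 6 (R)-2,4,6-tris(benzyloxy)-5-(2-methylbutanoyl)benzene-1,3-dicarbaldehyde
Conditions: BnBr (4.5 equiv), K2CO3 (5 equiv), Bu4NI (cat.), DMF, rt → 50 °C
Reagents that add atoms: benzyl bromide, BrCc1ccccc1
Why: Williamson etherification in a dipolar aprotic solvent should give O-alkylation at all three phenoxides because every ring carbon already bears a carbonyl substituent, and carbonate is too weak a base to enolise the ketone.

**Step 5**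
Reactants: 6 (R)-2,4,6-tris(benzyloxy)-5-(2-methylbutanoyl)benzene-1,3-dicarbaldehyde; 7 Meldrum's acid (2,2-dimethyl-1,3-dioxane-4,6-dione)
Product: 9 (R)-5,5'-{[2,4,6-tris(benzyloxy)-5-(2-methylbutanoyl)-1,3-phenylene]bis(methylene)}bis(2,2-dimethyl-1,3-dioxane-4,6-dione), via bis(arylidene Meldrum's acid) 8 (not isolated)
Conditions: 7 (2.4 equiv), Hantzsch ester (2.4 equiv), L-proline (20 mol %), EtOH/CH2Cl2, rt
Reagents that add atoms: none
Why: Organocatalytic reductive Knoevenagel alkylation: the small, strongly C–H acidic Meldrum's acid should condense with both hindered aldehydes to 8, whose twisted, highly electrophilic alkenes take up hydride from the Hantzsch ester, while the hindered ketone does not condense.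

**Step 6**
Reactants: 9 bis(Meldrum's acid)
Product: 10 (R)-2,2'-{[2,4,6-tris(benzyloxy)-5-(2-methylbutanoyl)-1,3-phenylene]bis(methylene)}dimalonic acid
Conditions: 2 M aq. HCl/THF (1:3), 45 °C; EtOAc extraction, concentration below 40 °C
Reagents that add atoms: water, O
Why: Acid-catalysed hydrolysis of the cyclic isopropylidene acylal should release acetone and the substituted malonic acid, which does not decarboxylate below about 50 °C, and dilute acid touches neither the aryl benzyl ethers nor the α-centre.

**Step 7**
Reactants: 10 tetra-acid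
Product: 11 (R)-2,2'-{[2,4,6-tris(benzyloxy)-5-(2-methylbutanoyl)-1,3-phenylene]bis(methylene)}dimalonyl tetrachloride
Conditions: (COCl)2 (6 equiv), DMF (cat.), CH2Cl2, 0 °C → rt; evaporated, azeotroped with toluene, used at once
Reagents that add atoms: oxalyl chloride, O=C(Cl)C(Cl)=O
Why: Vilsmeier-catalysed conversion of monosubstituted malonic acids into malonyl dichlorides is standard, works at room temperature without Lewis acid so the ortho benzyl ethers should not be cleaved, and leaves only volatile by-products.

**Step 8**
Reactants: 12 3-pentanone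
Product: 13 (Z)-3-(trimethylsilyloxy)pent-2-ene (major isomer)
Conditions: TMSCl (1.2 equiv), NaI (1.2 equiv), Et3N (1.5 equiv), MeCN, rt; pentane extraction, distillation
Reagents that add atoms: chlorotrimethylsilane, C[Si](C)(C)Cl
Why: Soft enolisation with Me3SiI made in the flask and triethylamine silylates the symmetrical ketone to a single regioisomeric enol silane, mainly the thermodynamic Z isomer.

**Step 9**
Reactants: 11 bis(malonyl dichloride); 13 (Z)-3-(trimethylsilyloxy)pent-2-ene
Product: 16 (R)-3,3'-{[2,4,6-tris(benzyloxy)-5-(2-methylbutanoyl)-1,3-phenylene]bis(methylene)}bis(6-ethyl-4-hydroxy-5-methyl-2H-pyran-2-one), via bis(chlorocarbonyl ketene) 14 (not isolated), via bis(dioxoheptanoyl chloride) 15 (not isolated)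
Conditions: 13 (6 equiv), CH2Cl2, −78 °C → rt, then 35 °C, N2; aqueous work-up
Reagents that add atoms: none
Why: Each ArCH2CH(COCl)2 arm of 11 loses HCl to give the (chlorocarbonyl)ketene of 14, and the nucleophilic carbon of enol silane 13 adds to the ketene carbon to form C4–C5, silicon leaving as Me3SiCl to give the 3,5-dioxoacyl chloride arms of 15 (direct C-acylation by the doubly activated acid chloride would reach the same intermediate). The ethyl ketone of each arm then enolises and its oxygen adds to the remaining COCl carbon with loss of chloride, forming O1–C2 by a 6-exo-trig addition–elimination, and the pyran-2,4-dione tautomerises to the 4-hydroxy-2-pyrone, so that both pyrone rings close in the same operation. The closest known reaction type is the 4-hydroxy-2-pyrone synthesis from monosubstituted malonyl dichlorides or (chlorocarbonyl)ketenes and ketone silyl enol ethers. No stereocentre is created, and the existing α-centre should be left alone because no base is present and the doubly ortho-substituted, twisted aryl ketone enolises only slowly under the HCl formed. The step needs C-acylation of the enol silane before O-acylation, which the ketene or malonyl chloride electrophile gives in the absence of fluoride or Lewis acid, and it raises no regiochemical question because 3-pentanone has only one enol, so methyl falls on C5 and ethyl on C6. The benzyl ethers keep the ring oxygens from lactonising onto the malonyl units, and the excess of 13 takes up HCl and outcompetes acylation between the two arms.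

**Step 10**
Reactants: 16 tri-O-benzyl ether of the target
Product: 17 (R)-3,3'-{[2,4,6-trihydroxy-5-(2-methylbutanoyl)-1,3-phenylene]bis(methylene)}bis(6-ethyl-4-hydroxy-5-methyl-2H-pyran-2-one) (target)
Conditions: H2 (1 atm), 10% Pd/C, EtOAc/THF, rt
Reagents that add atoms: none
Why: Neutral hydrogenolysis should cleave the three aryl benzyl ethers while the tetrasubstituted pyrone double bonds and the chelated acylphloroglucinol ketone resist Pd/C at 1 atm, and the absence of acid or base avoids methylene-bridge scrambling and epimerisation.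

**Compound list**
1 | (R)-2-methylbutanoic acid | CC[C@@H](C)C(=O)O | starting material
2 | (R)-2-methylbutanoyl chloride | CC[C@@H](C)C(=O)Cl | intermediate
3 | phloroglucinol (benzene-1,3,5-triol) | Oc1cc(O)cc(O)c1 | starting material
4 | (R)-2-methyl-1-(2,4,6-trihydroxyphenyl)butan-1-one | CC[C@@H](C)C(=O)c1c(O)cc(O)cc1O | intermediate
5 | (R)-2,4,6-trihydroxy-5-(2-methylbutanoyl)benzene-1,3-dicarbaldehyde | CC[C@@H](C)C(=O)c1c(O)c(C=O)c(O)c(C=O)c1O | intermediate
6 | (R)-2,4,6-tris(benzyloxy)-5-(2-methylbutanoyl)benzene-1,3-dicarbaldehyde | CC[C@@H](C)C(=O)c1c(OCc2ccccc2)c(C=O)c(OCc2ccccc2)c(C=O)c1OCc1ccccc1 | intermediate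
7 | Meldrum's acid (2,2-dimethyl-1,3-dioxane-4,6-dione) | CC1(C)OC(=O)CC(=O)O1 | starting material
8 | bis(arylidene Meldrum's acid): both CHO groups of 6 condensed to ArCH=C(Meldrum's acid), formed in situ | CC[C@@H](C)C(=O)c1c(OCc2ccccc2)c(C=C2C(=O)OC(C)(C)OC2=O)c(OCc2ccccc2)c(C=C2C(=O)OC(C)(C)OC2=O)c1OCc1ccccc1 | intermediate
9 | (R)-5,5'-{[2,4,6-tris(benzyloxy)-5-(2-methylbutanoyl)-1,3-phenylene]bis(methylene)}bis(2,2-dimethyl-1,3-dioxane-4,6-dione) | CC[C@@H](C)C(=O)c1c(OCc2ccccc2)c(CC2C(=O)OC(C)(C)OC2=O)c(OCc2ccccc2)c(CC2C(=O)OC(C)(C)OC2=O)c1OCc1ccccc1 | intermediate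
10 | (R)-2,2'-{[2,4,6-tris(benzyloxy)-5-(2-methylbutanoyl)-1,3-phenylene]bis(methylene)}dimalonic acid | CC[C@@H](C)C(=O)c1c(OCc2ccccc2)c(CC(C(=O)O)C(=O)O)c(OCc2ccccc2)c(CC(C(=O)O)C(=O)O)c1OCc1ccccc1 | intermediate
11 | (R)-2,2'-{[2,4,6-tris(benzyloxy)-5-(2-methylbutanoyl)-1,3-phenylene]bis(methylene)}dimalonyl tetrachloride | CC[C@@H](C)C(=O)c1c(OCc2ccccc2)c(CC(C(Cl)=O)C(Cl)=O)c(OCc2ccccc2)c(CC(C(Cl)=O)C(Cl)=O)c1OCc1ccccc1 | intermediate
12 | 3-pentanone | CCC(=O)CC | starting material
13 | (Z)-3-(trimethylsilyloxy)pent-2-ene | C/C=C(/CC)O[Si](C)(C)C | intermediate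
14 | bis(chlorocarbonyl ketene): each arm ArCH2–C(=C=O)–COCl, formed in situ | CC[C@@H](C)C(=O)c1c(OCc2ccccc2)c(CC(=C=O)C(Cl)=O)c(OCc2ccccc2)c(CC(=C=O)C(Cl)=O)c1OCc1ccccc1 | intermediate
15 | bis(dioxoheptanoyl chloride): each arm ArCH2–CH(COCl)–CO–CH(CH3)–CO–CH2CH3, new sp3 centres unassigned, formed in situ | CC[C@@H](C)C(=O)c1c(OCc2ccccc2)c(CC(C(Cl)=O)C(=O)C(C)C(=O)CC)c(OCc2ccccc2)c(CC(C(Cl)=O)C(=O)C(C)C(=O)CC)c1OCc1ccccc1 | intermediate
16 | (R)-3,3'-{[2,4,6-tris(benzyloxy)-5-(2-methylbutanoyl)-1,3-phenylene]bis(methylene)}bis(6-ethyl-4-hydroxy-5-methyl-2H-pyran-2-one) | CC[C@@H](C)C(=O)c1c(OCc2ccccc2)c(Cc2c(O)c(C)c(CC)oc2=O)c(OCc2ccccc2)c(Cc2c(O)c(C)c(CC)oc2=O)c1OCc1ccccc1 | intermediate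
17 | (R)-3,3'-{[2,4,6-trihydroxy-5-(2-methylbutanoyl)-1,3-phenylene]bis(methylene)}bis(6-ethyl-4-hydroxy-5-methyl-2H-pyran-2-one) | CCc1oc(=O)c(Cc2c(O)c(Cc3c(O)c(C)c(CC)oc3=O)c(O)c(C(=O)[C@H](C)CC)c2O)c(O)c1C | target

**Step count**
Total: 10 steps. Longest linear sequence: 9 steps (1 → 2 → 4 → 5 → 6 → 9 → 10 → 11 → 16 → 17; step 8 is a one-step side branch).

**Steps most likely to fail**

Step 9 (key step). The ortho benzyloxy oxygens may capture the ketene or acid chloride with loss of benzyl chloride (debenzylative lactonisation). The HCl released may protodesilylate the enol silane before C-acylation. The second arm may react incompletely, or the ketene may oligomerise. The fallback sets out from dialdehyde 6 and enol silane 13 and comes back to the route at 16. Enol silane 13 and malonyl dichloride (Et2O, −78 °C → rt) should give the parent pyrone 6-ethyl-4-hydroxy-5-methyl-2H-pyran-2-one F1 by the same type of annulation on an unhindered partner. Dialdehyde 6, F1 (2.2 equiv), Hantzsch ester and catalytic L-proline in CH2Cl2/EtOH should then give 16 by Knoevenagel condensation at C3 of the pyrone to the bis(3-arylidenepyran-2,4-dione) F2 and transfer hydrogenation in the same flask. This is the known three-component reductive alkylation of cyclic 1,3-dicarbonyl compounds, and it forms the CH2–C3 bonds instead of the pyrone rings.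

Step 4. Alkylation of the strongly chelated, weakly nucleophilic phenoxides may stop at partial etherification, or turn to C-benzylation with dearomatisation. The fallback sets out from 5 and comes back at 6. Mitsunobu etherification (BnOH, PPh3, DIAD, THF, 0 °C → rt) uses the high acidity of these phenols instead of fighting their low nucleophilicity, and it is base-free. It makes no compound outside the list (F0).

Step 6. The malonic acid may decarboxylate during ring opening, or the acylal may hydrolyse incompletely. The fallback sets out from 9 and comes back at 10. Alcoholysis of 9 in allyl alcohol/toluene at 80 °C should open both rings to the bis(allyl hydrogen malonate) F3. Pd(PPh3)4 (cat.) and morpholine in THF at rt, followed by cold acidification, should then remove the allyl groups to give tetra-acid 10 without any heating of the free malonic acid.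

**Further compounds**
F1 | step 9 | 6-ethyl-4-hydroxy-5-methyl-2H-pyran-2-one | CCc1oc(=O)cc(O)c1C
F2 | step 9 | bis(3-arylidenepyran-2,4-dione): both CHO groups of 6 condensed at C3 of F1, alkene geometry unassigned | CC[C@@H](C)C(=O)c1c(OCc2ccccc2)c(C=C2C(=O)OC(CC)=C(C)C2=O)c(OCc2ccccc2)c(C=C2C(=O)OC(CC)=C(C)C2=O)c1OCc1ccccc1
F0 | step 4 | none | none
F3 | step 6 | bis(allyl hydrogen malonate): each arm ArCH2–CH(CO2H)–CO2CH2CH=CH2, malonate centres unassigned | CC[C@@H](C)C(=O)c1c(OCc2ccccc2)c(CC(C(=O)O)C(=O)OCC=C)c(OCc2ccccc2)c(CC(C(=O)O)C(=O)OCC=C)c1OCc1ccccc1
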